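**Strategy**

Ring A bears oxygen on C5, C7 and C8a, and C6, flanked by the two phenolic carbons, holds the prenyl group; C5–C6–C7 is therefore the carbon chain of prenylmalonic acid, while C4a, C8a and C8 can come from a ring B dihydropyranone made beforehand. The route rests on disconnecting C4a–C5 and C7–C8. One (3+3) operation, a double C-acylation by 2-prenylmalonyl dichloride followed by enolisation, builds the whole aromatic ring with both phenols free and no protecting group. Its precursor is a cis-2,3-dimethyl-2,3-dihydro-4H-pyran-4-one that already contains O1, the C2 and C3 stereocentres (syn aldol) and, on the future C8, the ester side chain with its stereocentre (desymmetrised 3-propylglutarate).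

Key step: step 12

Assumption: in step 5 the quinidine-derived catalyst is taken to give the S half ester; the sense would be checked on the first batch and, if it is opposite, the quinine-derived pseudoenantiomer (DHQ)2AQN would be used with no other change.

**Route**

Step 1
Reactants: 1 (S)-4-benzyl-3-propionyloxazolidin-2-one; 2 acetaldehyde
Product: 4 (S)-4-benzyl-3-[(2S,3R)-3-hydroxy-2-methylbutanoyl]oxazolidin-2-one, via Z dibutylboron enolate 3 (not isolated)
Conditions: n-Bu2BOTf (1.1 equiv), i-Pr2NEt (1.2 equiv), CH2Cl2, −78 → 0 °C; 2 (3 equiv), −78 → 0 °C; pH 7 buffer, MeOH, 30% H2O2, 0 °C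
Reagents that add atoms: none
Why: Evans syn aldol reaction: the Z boron enolate 3 reacts through a chair Zimmerman–Traxler transition state on the enolate face away from the benzyl group, which should set 2S (methyl) and 3R (hydroxyl), the future C3 and C2 of ring B.

Step 2
Reactants: 4
Product: 5 (2S,3R)-3-hydroxy-N-methoxy-N,2-dimethylbutanamide
Conditions: MeNHOMe·HCl (3 equiv), AlMe3 (3 equiv), CH2Cl2, −20 → 0 °C; aq. KNaC4H4O6
Reagents that add atoms: N,O-dimethylhydroxylamine hydrochloride, CNOC.Cl
Why: Weinreb transamidation by the aluminium amide, directed to the exocyclic carbonyl by the free β-hydroxyl (as its aluminium alkoxide), should release the auxiliary without epimerising the α-centre.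

Step 3
Reactants: 5
Product: 6 (2S,3R)-N-methoxy-N,2-dimethyl-3-[(triethylsilyl)oxy]butanamide
Conditions: Et3SiCl (1.2 equiv), imidazole (2 equiv), CH2Cl2, 0 °C → rt
Reagents that add atoms: chlorotriethylsilane, CC[Si](Cl)(CC)CC
Why: Imidazole-promoted silylation of the secondary alcohol; the triethylsilyl ether withstands the Grignard and enolate steps yet falls to mild acid in step 8.

Step 4
Reactants: 6
Product: 7 (3S,4R)-3-methyl-4-[(triethylsilyl)oxy]pentan-2-one
Conditions: MeMgBr (1.5 equiv), THF, 0 °C; aq. NH4Cl
Reagents that add atoms: methylmagnesium bromide, C[Mg]Br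
Why: Grignard addition to the Weinreb amide stops at the ketone stage because the chelated tetrahedral intermediate survives until work-up, and no base strong enough to enolise the α-centre is present.

Step 5
Reactants: 8 3-propylglutaric anhydride (4-propyloxane-2,6-dione)
Product: 9 (3S)-3-(2-methoxy-2-oxoethyl)hexanoic acid
Conditions: MeOH (10 equiv), (DHQD)2AQN (0.2 equiv), Et2O, −40 °C; 1 M HCl wash (catalyst recovered)
Reagents that add atoms: methanol, CO
Why: Alkaloid-mediated enantioselective alcoholysis (desymmetrisation) of a prochiral cyclic anhydride: the quinuclidine nitrogen acts as a chiral general base that delivers methanol to one of the two enantiotopic carbonyl groups, which sets the S centre of the half ester (R in the target after the priority change).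

Step 6
Reactants: 9
Product: 10 methyl (3S)-3-[2-(1H-imidazol-1-yl)-2-oxoethyl]hexanoate
Conditions: 1,1'-carbonyldiimidazole (1.05 equiv), CH2Cl2, rt; cold water wash, Na2SO4, concentrate
Reagents that add atoms: 1,1'-carbonyldiimidazole, O=C(n1ccnc1)n1ccnc1
Why: Activation of the carboxylic acid as its N-acylimidazole by carbonyldiimidazole, driven by loss of CO2; the free imidazole is washed out because its N–H would quench the enolate of step 7.

Step 7
Reactants: 7; 10
Product: 12 methyl (3S)-3-[(5S,6R)-5-methyl-2,4-dioxo-6-(triethylsilyloxy)heptyl]hexanoate, via kinetic lithium enolate 11 (not isolated)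
Conditions: 7 (1.5 equiv), LiN(i-Pr)2 (commercial solution, 1.5 equiv), THF, −78 °C; 10 (1.0 equiv), −78 → −40 °C; aq. NH4Cl
Reagents that add atoms: none
Why: Crossed Claisen-type C-acylation of a ketone enolate: LiN(i-Pr)2 deprotonates the methyl side kinetically at −78 °C, the N-acylimidazole is far more electrophilic than the methyl ester, and the imidazolide set free deprotonates the diketone and so protects it from a second attack.

Step 8
Reactants: 12
Product: 14 methyl (3S)-3-{[(2R,3S)-2,3-dimethyl-4-oxo-3,4-dihydro-2H-pyran-6-yl]methyl}hexanoate (fragment 1), via desilylated hydroxy diketone 13 (not isolated)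
Conditions: CF3CO2H/CH2Cl2 (1:10), H2O (2 equiv), 0 °C → rt; aq. NaHCO3
Reagents that add atoms: none
Why: Acid-mediated desilylation and cyclodehydration of a δ-hydroxy β-diketone: the free hydroxyl can reach only the distal ketone in a six-membered hemiketal, loss of water gives the vinylogous ester, and because the C–O bond of the carbinol is never broken the syn aldol centres are retained as the cis-2,3-dimethyl pattern (2R,3S).

Step 9
Reactants: 15 diethyl malonate; 16 prenyl bromide (1-bromo-3-methylbut-2-ene)
Product: 18 diethyl 2-(3-methylbut-2-en-1-yl)malonate, via sodium malonate enolate 17 (not isolated)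
Conditions: 15 (1.5 equiv), NaH (1.05 equiv), THF, 0 °C; 16 (1.0 equiv), 0 °C → rt; distillation
Reagents that add atoms: none
Why: Malonic ester alkylation, an SN2 displacement on the primary allylic bromide, with the malonate in excess to suppress dialkylation.

Step 10
Reactants: 18
Product: 19 2-(3-methylbut-2-en-1-yl)malonic acid
Conditions: KOH (2.5 equiv), EtOH/H2O, rt; cold 1 M HCl to pH 2, EtOAc extraction, no heating
Reagents that add atoms: potassium hydroxide, [K+].[OH-]
Why: Saponification of both ester groups; acidification in the cold and work-up without heating should avoid decarboxylation and acid-induced lactonisation onto the alkene.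

Step 11
Reactants: 19
Product: 20 2-(3-methylbut-2-en-1-yl)malonyl dichloride (fragment 2)
Conditions: 1-chloro-N,N,2-trimethylprop-1-en-1-amine (2.05 equiv), CH2Cl2, 0 °C → rt; bulb-to-bulb distillation, used at once
Reagents that add atoms: 1-chloro-N,N,2-trimethylprop-1-en-1-amine, CC(C)=C(Cl)N(C)C
Why: The α-chloroenamine converts carboxylic acids into acid chlorides under neutral conditions with an amide as the only by-product, so that no hydrogen chloride meets the trisubstituted alkene.

Step 12
Reactants: 14; 20
Product: 24 methyl (3R)-3-[(2R,3S)-5,7-dihydroxy-2,3-dimethyl-6-(3-methylbut-2-en-1-yl)-4-oxochroman-8-yl]hexanoate, via chlorocarbonyl prenyl ketene 21 (not isolated), via C4a-acylated pyranone acid chloride 22 (not isolated), via ring A triketo tautomer 23 (not isolated)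
Conditions: 14 (1.0 equiv), 2,6-di-tert-butyl-4-methylpyridine (2.6 equiv), PhMe, 60 °C; 20 (1.2 equiv) added over 2 h; then 80 °C; aq. NaHCO3
Reagents that add atoms: none
Why: Proposed new method: the hindered pyridine removes HCl from 20 to give chlorocarbonyl ketene 21, which C-acylates C4a, the nucleophilic α-carbon of the vinylogous ester, to give 22; the C8 methylene of 22 is now vinylogous to the C4 and the C5 carbonyl, enolises to the exocyclic dienol and attacks the remaining acyl chloride through C8 (or, after a second loss of HCl, the dienyl ketene closes by 6π electrocyclisation) to give 23, which aromatises by two enolisations. The closest known reaction type is the cyclocondensation of malonyl dichlorides or chlorocarbonyl ketenes with ketones and enol ethers acting as 1,3-dinucleophiles (double C-acylation to cyclic triones and phloroglucinols, or C,O-acylation to 4-hydroxy-2-pyranones), not yet shown for a 2,3-dihydro-4H-pyran-4-one as the C,C-partner. Ring A closes in a 6-exo-trig C-acylation of C8 on C7, after the intermolecular C4a–C5 bond has tethered the electrophile. No stereocentre is formed, and C2, C3 and the side-chain centre are spectators because the only base is a weak, non-nucleophilic pyridine that also keeps free HCl away from the prenyl group. The step needs C-acylation at C4a and C8 to win over O-acylation: acylation at the C4 oxygen gives a dienol ester that remains an acyl donor and can re-enter the pathway, O1 is already locked in ring B so that a six-membered ring can only be completed through C8, and only the C,C-product aromatises, which removes it from every equilibrium. Slow addition of 20 keeps the ketene concentration low, which should hold back its self-condensation and the acylation of the product phenols.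

**Compound list**

1 | (S)-4-benzyl-3-propionyloxazolidin-2-one | CCC(=O)N1[C@@H](Cc2ccccc2)COC1=O | starting material
2 | acetaldehyde | CC=O | starting material
3 | (S)-4-benzyl-3-[(Z)-1-(dibutylboranyloxy)prop-1-en-1-yl]oxazolidin-2-one | C/C=C(\OB(CCCC)CCCC)N1[C@@H](Cc2ccccc2)COC1=O | intermediate
4 | (S)-4-benzyl-3-[(2S,3R)-3-hydroxy-2-methylbutanoyl]oxazolidin-2-one | C[C@@H](O)[C@H](C)C(=O)N1[C@@H](Cc2ccccc2)COC1=O | intermediate
5 | (2S,3R)-3-hydroxy-N-methoxy-N,2-dimethylbutanamide | C[C@@H](O)[C@H](C)C(=O)N(C)OC | intermediate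
6 | (2S,3R)-N-methoxy-N,2-dimethyl-3-[(triethylsilyl)oxy]butanamide | C[C@@H](O[Si](CC)(CC)CC)[C@H](C)C(=O)N(C)OC | intermediate
7 | (3S,4R)-3-methyl-4-[(triethylsilyl)oxy]pentan-2-one | C[C@@H](O[Si](CC)(CC)CC)[C@H](C)C(C)=O | intermediate
8 | 3-propylglutaric anhydride (4-propyloxane-2,6-dione) | CCCC1CC(=O)OC(=O)C1 | starting material
9 | (3S)-3-(2-methoxy-2-oxoethyl)hexanoic acid | CCC[C@H](CC(=O)OC)CC(=O)O | intermediate
10 | methyl (3S)-3-[2-(1H-imidazol-1-yl)-2-oxoethyl]hexanoate | CCC[C@H](CC(=O)OC)CC(=O)n1ccnc1 | intermediate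
11 | lithium (3S,4R)-3-methyl-4-[(triethylsilyl)oxy]pent-1-en-2-olate | [Li]OC(=C)[C@@H](C)[C@@H](C)O[Si](CC)(CC)CC | intermediate
12 | methyl (3S)-3-[(5S,6R)-5-methyl-2,4-dioxo-6-(triethylsilyloxy)heptyl]hexanoate | CCC[C@H](CC(=O)OC)CC(=O)CC(=O)[C@@H](C)[C@@H](C)O[Si](CC)(CC)CC | intermediate
13 | methyl (3S)-3-[(5S,6R)-6-hydroxy-5-methyl-2,4-dioxoheptyl]hexanoate | CCC[C@H](CC(=O)OC)CC(=O)CC(=O)[C@@H](C)[C@@H](C)O | intermediate
14 | methyl (3S)-3-{[(2R,3S)-2,3-dimethyl-4-oxo-3,4-dihydro-2H-pyran-6-yl]methyl}hexanoate (fragment 1) | CCC[C@H](CC(=O)OC)CC1=CC(=O)[C@@H](C)[C@@H](C)O1 | intermediate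
15 | diethyl malonate | CCOC(=O)CC(=O)OCC | starting material
16 | prenyl bromide (1-bromo-3-methylbut-2-ene) | CC(C)=CCBr | starting material
17 | sodium 1,3-diethoxy-1,3-dioxopropan-2-ide | [Na+].CCOC(=O)[CH-]C(=O)OCC | intermediate
18 | diethyl 2-(3-methylbut-2-en-1-yl)malonate | CCOC(=O)C(CC=C(C)C)C(=O)OCC | intermediate
19 | 2-(3-methylbut-2-en-1-yl)malonic acid | CC(C)=CCC(C(=O)O)C(=O)O | intermediate
20 | 2-(3-methylbut-2-en-1-yl)malonyl dichloride (fragment 2) | CC(C)=CCC(C(=O)Cl)C(=O)Cl | intermediate
21 | 2-(chlorocarbonyl)-5-methylhexa-1,4-dien-1-one (chlorocarbonyl prenyl ketene) | CC(C)=CCC(=C=O)C(=O)Cl | intermediate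
22 | methyl (3S)-3-({(2R,3S)-5-[2-(chlorocarbonyl)-5-methylhex-4-enoyl]-2,3-dimethyl-4-oxo-3,4-dihydro-2H-pyran-6-yl}methyl)hexanoate (mixture at the malonyl carbon) | CCC[C@H](CC(=O)OC)CC1=C(C(=O)C(CC=C(C)C)C(=O)Cl)C(=O)[C@@H](C)[C@@H](C)O1 | intermediate
23 | methyl (3R)-3-[(2R,3S)-2,3-dimethyl-6-(3-methylbut-2-en-1-yl)-4,5,7-trioxo-3,4,5,6,7,8-hexahydro-2H-chromen-8-yl]hexanoate (mixture at C6 and C8) | CCC[C@H](CC(=O)OC)C1C(=O)C(CC=C(C)C)C(=O)C2=C1O[C@H](C)[C@H](C)C2=O | intermediate
24 | methyl (3R)-3-[(2R,3S)-5,7-dihydroxy-2,3-dimethyl-6-(3-methylbut-2-en-1-yl)-4-oxochroman-8-yl]hexanoate | CCC[C@H](CC(=O)OC)c1c(O)c(CC=C(C)C)c(O)c2c1O[C@H](C)[C@H](C)C2=O | target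

**Step count and risks**

Total: 12 steps. Longest linear sequence: 7 steps (steps 1, 2, 3, 4, 7, 8 and 12).

Steps most likely to fail:

1. Step 12. The deactivated enol ether carbon C4a may be acylated too slowly, so that the ketene is consumed by self-condensation. Acylation may also end on the C4 oxygen and give a fused 4-hydroxy-2-pyranone instead of ring A. Prolonged heating could enolise C3 or lactonise the 7-hydroxyl onto the ester. The fallback keeps ring B ahead of ring A but closes ring A by a Claisen condensation using known acyl ketene (dioxinone) chemistry. It sets out from Weinreb amide 6, half ester 9 and prenyl bromide 16 and returns at target 24.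
   - The lithium dienolate of commercial 2,2,6-trimethyl-4H-1,3-dioxin-4-one (LiN(SiMe3)2, THF, −78 °C) would be acylated by 6 to give 2,2-dimethyl-6-[(3S,4R)-3-methyl-2-oxo-4-(triethylsilyloxy)pentyl]-4H-1,3-dioxin-4-one F1.
   - Acid 9 would be converted (oxalyl chloride, cat. DMF, CH2Cl2) into methyl (3R)-3-(2-chloro-2-oxoethyl)hexanoate F2.
   - F2 would C-acylate the active methylene of F1 (MgCl2, pyridine, CH2Cl2) to give methyl (3S)-3-[(5S,6R)-3-(2,2-dimethyl-4-oxo-4H-1,3-dioxin-6-yl)-5-methyl-2,4-dioxo-6-(triethylsilyloxy)heptyl]hexanoate F3.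
   - CF3CO2H in CH2Cl2 would remove the silyl group and close ring B as in step 8, giving methyl (3S)-3-{[(2R,3S)-5-(2,2-dimethyl-4-oxo-4H-1,3-dioxin-6-yl)-2,3-dimethyl-4-oxo-3,4-dihydro-2H-pyran-6-yl]methyl}hexanoate F4. The dioxinone masks C5 as an enol ether, so only the C8a ketone can take up the hydroxyl.
   - Heating F4 with MeOH in PhMe (110 °C) would expel acetone and trap the acyl ketene as methyl (3S)-3-{[(2R,3S)-5-(3-methoxy-3-oxopropanoyl)-2,3-dimethyl-4-oxo-3,4-dihydro-2H-pyran-6-yl]methyl}hexanoate F5.
   - The active methylene of F5 would be alkylated with 16 (K2CO3, acetone) to give methyl (3S)-3-({(2R,3S)-5-[2-(methoxycarbonyl)-5-methylhex-4-enoyl]-2,3-dimethyl-4-oxo-3,4-dihydro-2H-pyran-6-yl}methyl)hexanoate F6.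
   - Mg(OMe)2 in MeOH would close ring A by Claisen condensation of the C8 carbanion onto the malonyl ester, and aromatisation would give 24.

2. Step 7. Proton transfer from the acyl donor or from the product to the enolate, O-acylation, or attack on the methyl ester could hold back the C-acylation. The fallback makes the same C–C bond by an aldol addition and adjusts the oxidation level afterwards. It sets out from half ester 9 and ketone 7 and returns at diketone 12.
   - 9 would be converted (EtSH, EDC·HCl, DMAP, CH2Cl2) into methyl (3R)-3-[2-(ethylsulfanyl)-2-oxoethyl]hexanoate F7.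
   - Fukuyama reduction (Et3SiH, Pd/C, acetone) would give methyl (3S)-3-(2-oxoethyl)hexanoate F8.
   - Aldol addition of enolate 11 (THF, −78 °C) would give methyl (3S)-3-[(5S,6R)-2-hydroxy-5-methyl-4-oxo-6-(triethylsilyloxy)heptyl]hexanoate F9 as a mixture at the new carbinol, which is of no consequence.
   - Dess–Martin oxidation would give 12.

3. Step 5. The catalyst may discriminate the two enantiotopic carbonyl groups incompletely, and the minor enantiomer would be carried through as a diastereomer of 24. The fallback replaces anhydride alcoholysis by enzymatic desymmetrisation of the diester. It sets out from anhydride 8 and returns at half ester 9.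
   - Acid-catalysed methanolysis (MeOH, cat. H2SO4, reflux) would give dimethyl 3-propylpentanedioate F10.
   - Monohydrolysis by a hydrolase (immobilised lipase B of Candida antarctica or pig liver esterase, phosphate buffer pH 7, the enzyme chosen by a short screen for the S acid) would give 9.

Further compounds
F1 | step 12 | 2,2-dimethyl-6-[(3S,4R)-3-methyl-2-oxo-4-(triethylsilyloxy)pentyl]-4H-1,3-dioxin-4-one | C[C@@H](O[Si](CC)(CC)CC)[C@H](C)C(=O)CC1=CC(=O)OC(C)(C)O1
F2 | step 12 | methyl (3R)-3-(2-chloro-2-oxoethyl)hexanoate | CCC[C@H](CC(=O)OC)CC(=O)Cl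
F3 | step 12 | methyl (3S)-3-[(5S,6R)-3-(2,2-dimethyl-4-oxo-4H-1,3-dioxin-6-yl)-5-methyl-2,4-dioxo-6-(triethylsilyloxy)heptyl]hexanoate | CCC[C@H](CC(=O)OC)CC(=O)C(C(=O)[C@@H](C)[C@@H](C)O[Si](CC)(CC)CC)C1=CC(=O)OC(C)(C)O1
F4 | step 12 | methyl (3S)-3-{[(2R,3S)-5-(2,2-dimethyl-4-oxo-4H-1,3-dioxin-6-yl)-2,3-dimethyl-4-oxo-3,4-dihydro-2H-pyran-6-yl]methyl}hexanoate | CCC[C@H](CC(=O)OC)CC1=C(C2=CC(=O)OC(C)(C)O2)C(=O)[C@@H](C)[C@@H](C)O1
F5 | step 12 | methyl (3S)-3-{[(2R,3S)-5-(3-methoxy-3-oxopropanoyl)-2,3-dimethyl-4-oxo-3,4-dihydro-2H-pyran-6-yl]methyl}hexanoate | CCC[C@H](CC(=O)OC)CC1=C(C(=O)CC(=O)OC)C(=O)[C@@H](C)[C@@H](C)O1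
F6 | step 12 | methyl (3S)-3-({(2R,3S)-5-[2-(methoxycarbonyl)-5-methylhex-4-enoyl]-2,3-dimethyl-4-oxo-3,4-dihydro-2H-pyran-6-yl}methyl)hexanoate | CCC[C@H](CC(=O)OC)CC1=C(C(=O)C(CC=C(C)C)C(=O)OC)C(=O)[C@@H](C)[C@@H](C)O1
F7 | step 7 | methyl (3R)-3-[2-(ethylsulfanyl)-2-oxoethyl]hexanoate | CCC[C@H](CC(=O)OC)CC(=O)SCC
F8 | step 7 | methyl (3S)-3-(2-oxoethyl)hexanoate | CCC[C@H](CC(=O)OC)CC=O
F9 | step 7 | methyl (3S)-3-[(5S,6R)-2-hydroxy-5-methyl-4-oxo-6-(triethylsilyloxy)heptyl]hexanoate | CCC[C@H](CC(=O)OC)CC(O)CC(=O)[C@@H](C)[C@@H](C)O[Si](CC)(CC)CC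
F10 | step 5 | dimethyl 3-propylpentanedioate | CCCC(CC(=O)OC)CC(=O)OC
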